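**Strategy.** The tetralin is disconnected across ring A: bonds C4a–C5 and C8–C8a are formed on a ring B cyclohexanone that already carries C1, C2 and C3 in their final all-trans arrangement. The feature exploited is the 6-methoxy-7-hydroxy pattern of ring A (C4a, C5, C6, C7, C8, C8a): C5–C8 with both oxygens map onto 3-methoxybut-3-en-2-one, so one enamine Robinson annulation closes ring A as a 6-methoxy-7-oxo cyclohexenone with the oxygen pattern fixed by connectivity; dehydrogenation then gives the C7 phenol. The precursor is the all-trans 2-aryl-3-(benzyloxymethyl)-4-(silyloxymethyl)cyclohexanone, built from a desymmetrised 4-substituted cyclohexenone by cuprate addition and enol silane arylation.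

Key step: step 9

Remark on locants: bicyclic compounds carry the tetralin locants of the target (C1 aryl carbon, C2, C3, C4, C4a, C5–C8, C8a); monocyclic compounds carry cyclohexanone locants.
Assumption: the chiral lithium amide is taken to show the same sense of induction as with 4-tert-butylcyclohexanone, where the (R,R)-amide gives the (S)-enol silane; the (S,S)-amide is therefore used to enter the (R)-series.
Remark: 4-(hydroxymethyl)cyclohexan-1-one and (tributylstannyl)methanol are taken as purchased materials.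

Step 1
Reactants: 1 4-(hydroxymethyl)cyclohexan-1-one
Product: 2 4-{[tert-butyl(diphenyl)silyl]oxymethyl}cyclohexan-1-one
Conditions: TBDPSCl, imidazole, DMF, 0 °C → rt
Reagents that add atoms: tert-butyl(chloro)diphenylsilane, CC(C)(C)[Si](Cl)(c1ccccc1)c1ccccc1
Why: Silylation of an unhindered primary alcohol (substitution at silicon with imidazole as base) should be clean and gives an ether that withstands every later step up to the final deprotection.

Step 2
Reactants: 2 4-{[tert-butyl(diphenyl)silyl]oxymethyl}cyclohexan-1-one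
Product: 3 tert-butyl(diphenyl){[(1R)-4-(trimethylsilyloxy)cyclohex-3-en-1-yl]methoxy}silane
Conditions: (S,S)-[PhCH(Me)]2NH, n-BuLi, THF, −78 °C; TMSCl, then 2, −100 → −78 °C; Et3N, NaHCO3 work-up
Reagents that add atoms: chlorotrimethylsilane, C[Si](C)(C)Cl
Why: Enantioselective deprotonation by a C2-symmetric chiral lithium amide with in situ silyl trapping (desymmetrisation of a 4-substituted cyclohexanone) should make the CH2OSi-bearing carbon stereogenic as R, the reagent choosing one of the two enantiotopic axial α-protons of the chair.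

Step 3
Reactants: 3 tert-butyl(diphenyl){[(1R)-4-(trimethylsilyloxy)cyclohex-3-en-1-yl]methoxy}silane
Product: 4 (4R)-4-{[tert-butyl(diphenyl)silyl]oxymethyl}cyclohex-2-en-1-one
Conditions: Pd(OAc)2 (10 mol%), O2 (1 atm), DMSO, rt
Reagents that add atoms: none
Why: Saegusa–Ito oxidation: divalent palladium palladates the enol silane carbon and β-hydride elimination places the double bond on the side defined in step 2, leaving the γ-stereocentre untouched.

Step 4
Reactants: 5 (tributylstannyl)methanol
Product: 6 [(benzyloxy)methyl]tributylstannane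
Conditions: NaH, BnBr, Bu4NI (cat.), THF, 0 °C → rt
Reagents that add atoms: benzyl bromide, BrCc1ccccc1
Why: Williamson etherification of the primary alkoxide with benzyl bromide is a standard way to this α-alkoxymethyl stannane.

Step 5
Reactants: 4 (4R)-4-{[tert-butyl(diphenyl)silyl]oxymethyl}cyclohex-2-en-1-one; 6 [(benzyloxy)methyl]tributylstannane
Product: 9 tert-butyl{[(1R,2S)-2-(benzyloxymethyl)-4-(trimethylsilyloxy)cyclohex-3-en-1-yl]methoxy}diphenylsilane (1,2-trans), via (benzyloxymethyl)lithium 7 (not isolated), via lithium bis(benzyloxymethyl)cuprate 8 (not isolated)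
Conditions: 6, n-BuLi, THF, −78 °C; CuBr·SMe2 (0.5 equiv per Li), −78 °C; TMSCl, then 4, −78 °C; Et3N, aq NH4Cl/NH3 work-up
Reagents that add atoms: chlorotrimethylsilane, C[Si](C)(C)Cl
Why: Tin–lithium exchange gives the α-alkoxy organolithium, whose Gilman cuprate should add 1,4 under TMSCl acceleration anti to the pseudoequatorial CH2OSi group (substrate control, new centre trans), the enolate being kept as its regiodefined enol silane.

Step 6
Reactants: 10 4-bromo-2-methoxyphenol
Product: 11 (4-bromo-2-methoxyphenoxy)triisopropylsilane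
Conditions: TIPSCl, imidazole, DMF, rt
Reagents that add atoms: chlorotriisopropylsilane, CC(C)[Si](Cl)(C(C)C)C(C)C
Why: Phenol silylation gives a bulky aryl silyl ether that tolerates fluoride-mediated coupling, amines, amide bases and hydrogenolysis.

Step 7
Reactants: 9 tert-butyl{[(1R,2S)-2-(benzyloxymethyl)-4-(trimethylsilyloxy)cyclohex-3-en-1-yl]methoxy}diphenylsilane; 11 (4-bromo-2-methoxyphenoxy)triisopropylsilane
Product: 12 (2S,3S,4R)-3-(benzyloxymethyl)-4-{[tert-butyl(diphenyl)silyl]oxymethyl}-2-[3-methoxy-4-(triisopropylsilyloxy)phenyl]cyclohexan-1-one (all-trans)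
Conditions: Pd(OAc)2 (5 mol%), P(t-Bu)3 (10 mol%), Bu3SnF (1.4 equiv), PhMe, 85 °C; then DBU (0.2 equiv), rt
Reagents that add atoms: none
Why: Palladium-catalysed α-arylation of a silyl enol ether (oxidative addition of the bromide to zerovalent palladium, transmetalation of the tin enolate, reductive elimination) should form the aryl bond only at the enol silane carbon, and base equilibration of this epimerisable centre should place the aryl group equatorial, trans to its neighbour.

Step 8
Reactants: 13 3,3-dimethoxybutan-2-one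
Product: 14 3-methoxybut-3-en-2-one
Conditions: TsOH·H2O (cat.), neat, 150 °C, MeOH distilled off; redistil
Reagents that add atoms: none
Why: Acid-catalysed loss of methanol from the ketal (enol ether formation), driven by distillation, is the established preparation of this 2-methoxy enone.

Step 9
Reactants: 12 (2S,3S,4R)-3-(benzyloxymethyl)-4-{[tert-butyl(diphenyl)silyl]oxymethyl}-2-[3-methoxy-4-(triisopropylsilyloxy)phenyl]cyclohexan-1-one; 14 3-methoxybut-3-en-2-one
Product: 17 (1S,2R,3R)-2-(benzyloxymethyl)-3-{[tert-butyl(diphenyl)silyl]oxymethyl}-6-methoxy-1-[3-methoxy-4-(triisopropylsilyloxy)phenyl]-2,3,4,4a,5,6-hexahydronaphthalen-7(1H)-one (C8=C8a enone; C4a/C6 unspecified), via C4a-side pyrrolidine enamine 15 (not isolated), via Michael adduct 1,5-diketone 16 (not isolated)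
Conditions: pyrrolidine (3 equiv), TsOH (cat.), PhMe, reflux, Dean–Stark; evaporate; 14 (2 equiv), dioxane, rt → 80 °C; NaOAc/AcOH/H2O, 80 °C
Reagents that add atoms: none
Why: Pyrrolidine condenses with the C8a ketone to the less substituted enamine (C8a=C4a), whose β-carbon adds to the CH2 terminus of the 2-methoxy enone (C4a–C5); hydrolysis gives the 1,5-diketone, whose methyl ketone carbon C8 then attacks C8a and water is lost, i.e. a Stork enamine Michael addition followed by intramolecular aldol condensation, the classical Robinson annulation. Ring A closes in a 6-exo-trig (enolexo) aldol mode, whereas attack of C1 on the C7 carbonyl would give a bridged ketol that cannot dehydrate and should revert. The new centres C4a and C6 form without control and need none, since both become sp2 on aromatisation. The step needs regioselection for C4a over the benzylic C1; the substrate secures it through allylic strain that disfavours the tetrasubstituted aryl enamine and through the C2 substituent, which blocks quaternisation at C1. C1 can epimerise by iminium–enamine exchange but should remain trans to C2 because the aryl group is equatorial in the all-equatorial ring B chair. The oxygen pattern follows from connectivity, the methoxy-bearing acceptor carbon becoming C6 and the acceptor carbonyl C7.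

Step 10
Reactants: 17 (1S,2R,3R)-6-methoxy-7-oxo octalone from step 9
Product: 20 (1S,2R,3R)-2-(benzyloxymethyl)-3-{[tert-butyl(diphenyl)silyl]oxymethyl}-6-methoxy-1-[3-methoxy-4-(triisopropylsilyloxy)phenyl]-1,2,3,4-tetrahydronaphthalen-7-ol, via trimethylsilyl dienol ether 18 (not isolated), via 4H-cyclohexa-2,5-dienone 19 (not isolated)
Conditions: LiN(i-Pr)2, THF, −78 °C; TMSCl, −78 → 0 °C; evaporate, pentane filtration; Pd(OAc)2 (1.1 equiv), MeCN, rt
Reagents that add atoms: none
Why: Kinetic deprotonation at the only α-CH (C6) followed by Saegusa–Ito oxidation can only eliminate toward C5, and the resulting 4H-dienone should tautomerise at once to the C7 phenol, erasing C4a and C6 without involving C1.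

Step 11
Reactants: 20 (1S,2R,3R)-tetrahydronaphthalen-7-ol from step 10
Product: 21 tert-butyl{[(1S,2R,3R)-2-(benzyloxymethyl)-6-methoxy-1-[3-methoxy-4-(triisopropylsilyloxy)phenyl]-7-(triisopropylsilyloxy)-1,2,3,4-tetrahydronaphthalen-3-yl]methoxy}diphenylsilane
Conditions: TIPSCl, imidazole, DMF, rt
Reagents that add atoms: chlorotriisopropylsilane, CC(C)[Si](Cl)(C(C)C)C(C)C
Why: Phenol silylation masks the C7 hydroxyl so that only the C9' alcohol can be acylated later.

Step 12
Reactants: 21 fully protected tetralin benzyl ether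
Product: 22 [(1S,2R,3R)-3-{[tert-butyl(diphenyl)silyl]oxymethyl}-6-methoxy-1-[3-methoxy-4-(triisopropylsilyloxy)phenyl]-7-(triisopropylsilyloxy)-1,2,3,4-tetrahydronaphthalen-2-yl]methanol
Conditions: H2 (1 atm), Pd/C (10%), EtOAc, rt
Reagents that add atoms: none
Why: Hydrogenolysis of the benzyl ether frees only the C9' alcohol; silyl ethers are inert and no alkene or benzylic C–O bond is present at this stage.

Step 13
Reactants: 23 (E)-4-hydroxycinnamic acid
Product: 25 (E)-3-[4-(tert-butyldimethylsilyloxy)phenyl]prop-2-enoic acid, via bis-silylated silyl ester 24 (not isolated)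
Conditions: TBSCl (2.5 equiv), imidazole, DMF, rt; then AcOH/THF/H2O, rt
Reagents that add atoms: tert-butyl(chloro)dimethylsilane, CC(C)(C)[Si](C)(C)Cl
Why: Exhaustive silylation followed by selective hydrolysis of the much more labile silyl ester should leave the phenol protected and the acid free.

Step 14
Reactants: 22 C9' primary alcohol; 25 (E)-3-[4-(tert-butyldimethylsilyloxy)phenyl]prop-2-enoic acid
Product: 26 [(1S,2R,3R)-3-{[tert-butyl(diphenyl)silyl]oxymethyl}-6-methoxy-1-[3-methoxy-4-(triisopropylsilyloxy)phenyl]-7-(triisopropylsilyloxy)-1,2,3,4-tetrahydronaphthalen-2-yl]methyl (E)-3-[4-(tert-butyldimethylsilyloxy)phenyl]prop-2-enoate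
Conditions: DCC, DMAP (cat.), CH2Cl2, 0 °C → rt
Reagents that add atoms: none
Why: Steglich esterification acylates the only free hydroxyl, and the E alkene is not affected.

Step 15
Reactants: 26 fully silylated ester
Product: 27 [(1S,2R,3R)-7-hydroxy-1-(4-hydroxy-3-methoxyphenyl)-3-(hydroxymethyl)-6-methoxy-1,2,3,4-tetrahydronaphthalen-2-yl]methyl (E)-3-(4-hydroxyphenyl)prop-2-enoate (target)
Conditions: Bu4NF, AcOH (1:1, excess), THF, 0 °C → rt
Reagents that add atoms: none
Why: Buffered fluoride desilylation should cleave the three aryl silyl ethers and the primary silyl ether while the acetic acid keeps phenoxide and alkoxide levels too low for ester cleavage or acyl migration.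

**Compound list**

1 | 4-(hydroxymethyl)cyclohexan-1-one | O=C1CCC(CO)CC1 | starting material
2 | 4-{[tert-butyl(diphenyl)silyl]oxymethyl}cyclohexan-1-one | O=C1CCC(CO[Si](c2ccccc2)(c2ccccc2)C(C)(C)C)CC1 | intermediate
3 | tert-butyl(diphenyl){[(1R)-4-(trimethylsilyloxy)cyclohex-3-en-1-yl]methoxy}silane | C[Si](C)(C)OC1=CC[C@H](CO[Si](c2ccccc2)(c2ccccc2)C(C)(C)C)CC1 | intermediate
4 | (4R)-4-{[tert-butyl(diphenyl)silyl]oxymethyl}cyclohex-2-en-1-one | O=C1CC[C@@H](CO[Si](c2ccccc2)(c2ccccc2)C(C)(C)C)C=C1 | intermediate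
5 | (tributylstannyl)methanol | CCCC[Sn](CCCC)(CCCC)CO | starting material
6 | [(benzyloxy)methyl]tributylstannane | CCCC[Sn](CCCC)(CCCC)COCc1ccccc1 | intermediate
7 | (benzyloxymethyl)lithium | [Li]COCc1ccccc1 | intermediate (not isolated)
8 | lithium bis(benzyloxymethyl)cuprate | [Li+].[Cu-](COCc1ccccc1)COCc1ccccc1 | intermediate (not isolated)
9 | tert-butyl{[(1R,2S)-2-(benzyloxymethyl)-4-(trimethylsilyloxy)cyclohex-3-en-1-yl]methoxy}diphenylsilane | C[Si](C)(C)OC1=C[C@@H](COCc2ccccc2)[C@H](CO[Si](c2ccccc2)(c2ccccc2)C(C)(C)C)CC1 | intermediate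
10 | 4-bromo-2-methoxyphenol | COc1cc(Br)ccc1O | starting material
11 | (4-bromo-2-methoxyphenoxy)triisopropylsilane | COc1cc(Br)ccc1O[Si](C(C)C)(C(C)C)C(C)C | intermediate
12 | (2S,3S,4R)-3-(benzyloxymethyl)-4-{[tert-butyl(diphenyl)silyl]oxymethyl}-2-[3-methoxy-4-(triisopropylsilyloxy)phenyl]cyclohexan-1-one | COc1cc([C@H]2C(=O)CC[C@@H](CO[Si](c3ccccc3)(c3ccccc3)C(C)(C)C)[C@@H]2COCc2ccccc2)ccc1O[Si](C(C)C)(C(C)C)C(C)C | intermediate (key step precursor)
13 | 3,3-dimethoxybutan-2-one | CC(=O)C(C)(OC)OC | starting material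
14 | 3-methoxybut-3-en-2-one | COC(=C)C(C)=O | intermediate
15 | pyrrolidine enamine of 12 with the C8a=C4a double bond (ring B centres as in 12) | COc1cc([C@H]2C(N3CCCC3)=CC[C@@H](CO[Si](c3ccccc3)(c3ccccc3)C(C)(C)C)[C@@H]2COCc2ccccc2)ccc1O[Si](C(C)C)(C(C)C)C(C)C | intermediate (not isolated)
16 | 12 carrying a 2-methoxy-3-oxobutyl chain at C4a (C4a and C6 unspecified) | COc1cc([C@H]2C(=O)C(CC(OC)C(C)=O)C[C@@H](CO[Si](c3ccccc3)(c3ccccc3)C(C)(C)C)[C@@H]2COCc2ccccc2)ccc1O[Si](C(C)C)(C(C)C)C(C)C | intermediate (not isolated)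
17 | (1S,2R,3R)-2-(benzyloxymethyl)-3-{[tert-butyl(diphenyl)silyl]oxymethyl}-6-methoxy-1-[3-methoxy-4-(triisopropylsilyloxy)phenyl]-2,3,4,4a,5,6-hexahydronaphthalen-7(1H)-one (C4a and C6 unspecified) | COc1cc([C@H]2C3=CC(=O)C(OC)CC3C[C@@H](CO[Si](c3ccccc3)(c3ccccc3)C(C)(C)C)[C@@H]2COCc2ccccc2)ccc1O[Si](C(C)C)(C(C)C)C(C)C | intermediate (key step product)
18 | 7-trimethylsilyloxy dienol ether of 17 (C6=C7 and C8=C8a; C1, C2, C3 as in 17; C4a unspecified) | COc1cc([C@H]2C3=CC(O[Si](C)(C)C)=C(OC)CC3C[C@@H](CO[Si](c3ccccc3)(c3ccccc3)C(C)(C)C)[C@@H]2COCc2ccccc2)ccc1O[Si](C(C)C)(C(C)C)C(C)C | intermediate (not isolated)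
19 | 5,6-didehydro derivative of 17 (ring A 4H-cyclohexa-2,5-dienone; C4a unspecified) | COc1cc([C@H]2C3=CC(=O)C(OC)=CC3C[C@@H](CO[Si](c3ccccc3)(c3ccccc3)C(C)(C)C)[C@@H]2COCc2ccccc2)ccc1O[Si](C(C)C)(C(C)C)C(C)C | intermediate (not isolated)
20 | (1S,2R,3R)-2-(benzyloxymethyl)-3-{[tert-butyl(diphenyl)silyl]oxymethyl}-6-methoxy-1-[3-methoxy-4-(triisopropylsilyloxy)phenyl]-1,2,3,4-tetrahydronaphthalen-7-ol | COc1cc([C@H]2c3cc(O)c(OC)cc3C[C@@H](CO[Si](c3ccccc3)(c3ccccc3)C(C)(C)C)[C@@H]2COCc2ccccc2)ccc1O[Si](C(C)C)(C(C)C)C(C)C | intermediate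
21 | 7-O-triisopropylsilyl ether of 20 | COc1cc([C@H]2c3cc(O[Si](C(C)C)(C(C)C)C(C)C)c(OC)cc3C[C@@H](CO[Si](c3ccccc3)(c3ccccc3)C(C)(C)C)[C@@H]2COCc2ccccc2)ccc1O[Si](C(C)C)(C(C)C)C(C)C | intermediate
22 | [(1S,2R,3R)-3-{[tert-butyl(diphenyl)silyl]oxymethyl}-6-methoxy-1-[3-methoxy-4-(triisopropylsilyloxy)phenyl]-7-(triisopropylsilyloxy)-1,2,3,4-tetrahydronaphthalen-2-yl]methanol | COc1cc([C@H]2c3cc(O[Si](C(C)C)(C(C)C)C(C)C)c(OC)cc3C[C@@H](CO[Si](c3ccccc3)(c3ccccc3)C(C)(C)C)[C@@H]2CO)ccc1O[Si](C(C)C)(C(C)C)C(C)C | intermediate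
23 | (E)-4-hydroxycinnamic acid | OC(=O)/C=C/c1ccc(O)cc1 | starting material
24 | tert-butyldimethylsilyl (E)-3-[4-(tert-butyldimethylsilyloxy)phenyl]prop-2-enoate | CC(C)(C)[Si](C)(C)OC(=O)/C=C/c1ccc(O[Si](C)(C)C(C)(C)C)cc1 | intermediate (not isolated)
25 | (E)-3-[4-(tert-butyldimethylsilyloxy)phenyl]prop-2-enoic acid | OC(=O)/C=C/c1ccc(O[Si](C)(C)C(C)(C)C)cc1 | intermediate
26 | (E)-4-(tert-butyldimethylsilyloxy)cinnamate ester of 22 at the C9' oxygen | COc1cc([C@H]2c3cc(O[Si](C(C)C)(C(C)C)C(C)C)c(OC)cc3C[C@@H](CO[Si](c3ccccc3)(c3ccccc3)C(C)(C)C)[C@@H]2COC(=O)/C=C/c2ccc(O[Si](C)(C)C(C)(C)C)cc2)ccc1O[Si](C(C)C)(C(C)C)C(C)C | intermediate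
27 | [(1S,2R,3R)-7-hydroxy-1-(4-hydroxy-3-methoxyphenyl)-3-(hydroxymethyl)-6-methoxy-1,2,3,4-tetrahydronaphthalen-2-yl]methyl (E)-3-(4-hydroxyphenyl)prop-2-enoate | COc1cc([C@H]2c3cc(O)c(OC)cc3C[C@@H](CO)[C@@H]2COC(=O)/C=C/c2ccc(O)cc2)ccc1O | target

**Step count.** Total: 15 steps. Longest linear sequence: 11 steps (1, 2, 3, 5, 7, 9, 10, 11, 12, 14, 15).

**Steps most likely to fail, riskiest first**

Step 9. Conjugate addition of the hindered enamine to the captodative 2-methoxy enone may be too slow, so that the acceptor polymerises or the enamine hydrolyses back before the C4a–C5 bond forms. The fallback sets out from 12 and installs the C6 oxygen after the annulation. The same enamine annulation is run with but-3-en-2-one, a much stronger acceptor, to give the 6-unsubstituted octalone F1. Kinetic enolisation (LiN(i-Pr)2, TMSCl, THF, −78 °C) gives the cross-conjugated trimethylsilyl dienol ether F2. Rubottom oxidation (mCPBA, NaHCO3, CH2Cl2, 0 °C, then citric acid) gives the 6-hydroxy enone F3. O-Methylation (Me3OBF4, 1,8-bis(dimethylamino)naphthalene, CH2Cl2) comes back to the route at 17.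

Step 10. Palladation and β-hydride elimination at the fully substituted, methoxy-bearing C6 may be slower than loss of the silyl group, so that the enone is simply returned. The fallback sets out from 17 and aromatises by hydride abstraction. Kinetic enolate trapping with TIPSOTf gives the triisopropylsilyl dienol ether F4, and DDQ (2,6-lutidine, CH2Cl2, 0 °C) dehydrogenates this silyloxydiene with retention of the silyl group. The fallback comes back at 21 and also replaces step 11.

Step 7. Transmetalation and reductive elimination at the β-branched enol silane may be slow, so that protodesilylation to the unarylated ketone or a second arylation competes. The fallback sets out from 4 and introduces the aryl group before the benzyloxymethyl group. α-Iodination (I2, pyridine, CH2Cl2) gives the 2-iodo enone F5. Bromide 11 is converted (n-BuLi, B(Oi-Pr)3, THF, −78 °C, then aq NH4Cl) into the arylboronic acid F6. Suzuki–Miyaura coupling (PdCl2(dppf), K3PO4, dioxane/H2O, 60 °C) gives the 2-aryl enone F7. Conjugate addition of cuprate 8 (TMSCl, −78 °C) anti to the C4 substituent, acidic hydrolysis of the enol silane and DBU equilibration come back to the route at 12.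

**Further compounds**

F1 | step 9 | (1S,2R,3R)-2-(benzyloxymethyl)-3-{[tert-butyl(diphenyl)silyl]oxymethyl}-1-[3-methoxy-4-(triisopropylsilyloxy)phenyl]-2,3,4,4a,5,6-hexahydronaphthalen-7(1H)-one (C4a unspecified) | COc1cc([C@H]2C3=CC(=O)CCC3C[C@@H](CO[Si](c3ccccc3)(c3ccccc3)C(C)(C)C)[C@@H]2COCc2ccccc2)ccc1O[Si](C(C)C)(C(C)C)C(C)C
F2 | step 9 | 7-trimethylsilyloxy dienol ether of F1 (C6=C7 and C8=C8a) | COc1cc([C@H]2C3=CC(O[Si](C)(C)C)=CCC3C[C@@H](CO[Si](c3ccccc3)(c3ccccc3)C(C)(C)C)[C@@H]2COCc2ccccc2)ccc1O[Si](C(C)C)(C(C)C)C(C)C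
F3 | step 9 | 6-hydroxy derivative of F1 (C4a and C6 unspecified) | COc1cc([C@H]2C3=CC(=O)C(O)CC3C[C@@H](CO[Si](c3ccccc3)(c3ccccc3)C(C)(C)C)[C@@H]2COCc2ccccc2)ccc1O[Si](C(C)C)(C(C)C)C(C)C
F4 | step 10 | 7-triisopropylsilyloxy dienol ether of 17 (C6=C7 and C8=C8a) | COc1cc([C@H]2C3=CC(O[Si](C(C)C)(C(C)C)C(C)C)=C(OC)CC3C[C@@H](CO[Si](c3ccccc3)(c3ccccc3)C(C)(C)C)[C@@H]2COCc2ccccc2)ccc1O[Si](C(C)C)(C(C)C)C(C)C
F5 | step 7 | (4R)-4-{[tert-butyl(diphenyl)silyl]oxymethyl}-2-iodocyclohex-2-en-1-one | O=C1CC[C@@H](CO[Si](c2ccccc2)(c2ccccc2)C(C)(C)C)C=C1I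
F6 | step 7 | [3-methoxy-4-(triisopropylsilyloxy)phenyl]boronic acid | COc1cc(B(O)O)ccc1O[Si](C(C)C)(C(C)C)C(C)C
F7 | step 7 | (4R)-4-{[tert-butyl(diphenyl)silyl]oxymethyl}-2-[3-methoxy-4-(triisopropylsilyloxy)phenyl]cyclohex-2-en-1-one | COc1cc(C2=C[C@H](CO[Si](c3ccccc3)(c3ccccc3)C(C)(C)C)CCC2=O)ccc1O[Si](C(C)C)(C(C)C)C(C)C
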